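Millimolar per hour is the unit we start in. Solid J dissolves to X, X turns reversibly into L and into E, and L turns reversibly into Q; L beyond its solubility comes out as crystals G.

J 10 mM; time 15 d

- at 15 d, what has stopped the reaction, if anything has (for what has run out or reacted, a solid counts together with what of it has only dissolved) (all of J has reacted / forward and back rates have come level / it is still moving)
- L at 15 d, in percent of the J charged
- E at 15 d, in percent of the J charged

- for L the G are counted in
- as a solid, counted per litre of solution: G, J
- at the start none of J is in solution
- what has only dissolved of J counts as not reacted
- the reaction counts as stopped when no species that holds the J changes by six tenths of a point or more over the second half of the time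
- run time (flask): 15 d

    X ⇌ L (K1 = 0.39, k1 = 0.15 h⁻¹)
    X ⇌ E (K2 = 2.9, k2 = 0.085 h⁻¹)
    L ⇌ Q (K3 = 2.4, k3 = 0.046 h⁻¹)
    G ⇌ L, rate k4*(cs4 - [L]) while solid is left; crystals form when [L] > cs4 (cs4 = 6.7 mM, k4 = 13 h⁻¹)
    J ⇌ X, rate k5*(cs5 - [X]) while solid is left; crystals form when [X] > cs5 (cs5 = 7.1 mM, k5 = 0.088 h⁻¹)

At the start this flask has no X in solution, so J goes in at 0.625 mM h⁻¹, a pace that would take 16.0 h for the charge. Two things slow it. Standing X multiplies the dissolving rate by one minus X over its solubility. The back runs bring each conversion's net rate down towards zero, each step by itself with a relaxation half-life of at most 0.443 d, short against 15 d.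

Where the slowing ends, X, L, E and Q stand in the ratio of their constants (thermodynamic control), and X is one part in 5.23. With X at its solubility, L would stand at 2.77 mM, less than its own solubility of 6.7 mM, so G does not come into it. The four dissolved forms then carry 37.1 mM: this is the holding capacity, the J the liquid can take up.

Our charge gives a dissolving factor at balance of 0.730, which stretches the time to about 21.9 h, somewhat more if X stands higher on the way. We commit to level rates by 15 d, with L at 7.46% and E at 55.5%.

The forecast gives forward and back rates have come level, L 7.46% and E 55.5%, holding that “the flask has reached equilibrium, with X still present rather than fully reacted”.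

The simulation gives forward and back rates have come level, L 7.46% and E 55.5%.

This charge was 27.0% of the holding capacity, and J stands at 0% after 15.0 d. E stops at 55.5% because of the backward run from E to X: the run without it puts E at 99.8% and changes the answer on what ended the reaction.

For the flask with 40 mM of J, the capacity lies below the charge, so at least 7.25% of J should stay solid. That flask's run shows J at 9.21%, X at 17.5% and E at 50.4% after 15.0 d.

All constants were chosen freely.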